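**Retrosynthetic overview**

Labels: ring A = resorcinol ring; ring B = catechol ring fused to the seven-membered ring; ring C = six-membered ring between rings A and D; ring D = central phenol ring (D1 carries C10, D3 the oxygen, D5 the bond to ring A, D6 carries C8); ring E = pendant catechol; C7 = CH2 on ring A, C8 = CH between rings B and D, C9 = CH bearing ring E, C10 = CH2 on ring D.
Feature: the two oxygens of ring A stand 1,3, and the two ring-A carbons that follow one of them carry, in turn, the biaryl bond to D5 and the C7 methylene; ring A is therefore an aromatised 4,5-disubstituted cyclohexane-1,3-dione, and its crowded biaryl bond can be made as an sp3–sp3 bond.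
Disconnection 1 (rings A and C): demethylation and aromatisation lead back to the dione, which opens by retro-Claisen and retro-Michael to a dibenzosuberane with an E-enone chain on C8 and a methyl acetate arm on D5.
Disconnection 2 (seven-membered ring, C8, C9): C9 comes from hydrogenation of a C9=C10 alkene anti to the C8 chain; C8 and the C8–D6 bond come from a rhodium-catalysed asymmetric conjugate addition of a D6 boronate to a ring-B enal held cis by a Z-triarylethene.
Disconnection 3: the triarylethene comes from two Suzuki couplings on a 1,1-dibromoalkene derived from 2-hydroxy-5-methoxybenzaldehyde, and the D5 arm from Claisen rearrangement and ozonolysis; rings B, D and E are bought, the seven-membered ring forms in step 11, rings C and A together in step 14.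

Key step: step 14

Assumption: iodine in methanol is taken to deliver ring A as its dimethyl ether; any monomethyl ether formed beside it is demethylated to the same product in step 16.

**Route**

Step 1
Reactants: 1 2-hydroxy-5-methoxybenzaldehyde; 2 allyl bromide
Product: 3 5-methoxy-2-(prop-2-en-1-yloxy)benzaldehyde
Conditions: K2CO3, DMF, 60 °C
Reagents that add atoms: none
Why: Williamson ether synthesis, in which the phenoxide is alkylated on oxygen by the allylic bromide under carbonate conditions that leave the aldehyde untouched.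

Step 2
Reactants: 3 5-methoxy-2-(prop-2-en-1-yloxy)benzaldehyde
Product: 4 2-hydroxy-5-methoxy-3-(prop-2-en-1-yl)benzaldehyde
Conditions: N,N-diethylaniline, 195 °C
Reagents that add atoms: none
Why: Aromatic Claisen rearrangement, in which the allyl group moves by a [3,3] shift to the only free ortho position (the future D5) and tautomerisation restores the phenol.

Step 3
Reactants: 4 2-hydroxy-5-methoxy-3-(prop-2-en-1-yl)benzaldehyde
Product: 5 2-formyl-4-methoxy-6-(prop-2-en-1-yl)phenyl trifluoromethanesulfonate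
Conditions: Tf2O, pyridine, CH2Cl2, 0 °C to rt
Reagents that add atoms: trifluoromethanesulfonic anhydride, O=S(=O)(OS(=O)(=O)C(F)(F)F)C(F)(F)F
Why: O-sulfonylation of the phenol, which turns the D6 oxygen into a coupling handle that is hindered enough to stay inert until step 9 and also deactivates ring D toward ozone.

Step 4
Reactants: 5 2-formyl-4-methoxy-6-(prop-2-en-1-yl)phenyl trifluoromethanesulfonate
Product: 6 2-(2,2-dibromoethenyl)-4-methoxy-6-(prop-2-en-1-yl)phenyl trifluoromethanesulfonate
Conditions: CBr4, PPh3, CH2Cl2, 0 °C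
Reagents that add atoms: carbon tetrabromide, BrC(Br)(Br)Br
Why: Ramirez dibromo-olefination (first stage of the Corey–Fuchs sequence), which converts the aldehyde into a 1,1-dibromoalkene whose two bromides differ in their position relative to ring D.

Step 5
Reactants: 6 2-(2,2-dibromoethenyl)-4-methoxy-6-(prop-2-en-1-yl)phenyl trifluoromethanesulfonate
Product: 7 methyl 2-[3-(2,2-dibromoethenyl)-5-methoxy-2-(trifluoromethanesulfonyloxy)phenyl]acetate
Conditions: O3, NaOH, MeOH/CH2Cl2, −78 °C
Reagents that add atoms: ozone, [O-][O+]=O; methanol, CO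
Why: Ozonolysis in basic methanol takes a terminal alkene directly to the methyl ester with loss of the terminal carbon, and the monosubstituted alkene should react far faster with ozone than the electron-poor dibromoalkene or the triflate-deactivated arene.

Step 6
Reactants: 7 methyl 2-[3-(2,2-dibromoethenyl)-5-methoxy-2-(trifluoromethanesulfonyloxy)phenyl]acetate; 8 (3,4-dimethoxyphenyl)boronic acid
Product: 9 methyl 2-{3-[(Z)-2-bromo-2-(3,4-dimethoxyphenyl)ethenyl]-5-methoxy-2-(trifluoromethanesulfonyloxy)phenyl}acetate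
Conditions: Pd2(dba)3, P(2-furyl)3, Na2CO3 (aq.), 1,4-dioxane, 65 °C
Reagents that add atoms: none
Why: Suzuki–Miyaura coupling, in which oxidative addition takes the less hindered C–Br bond trans to ring D, so that ring E enters trans to ring D and the bromide reacts ahead of the hindered aryl triflate.

Step 7
Reactants: 10 2-bromo-4,5-dimethoxybenzaldehyde
Product: 11 4,5-dimethoxy-2-(4,4,5,5-tetramethyl-1,3,2-dioxaborolan-2-yl)benzaldehyde
Conditions: PdCl2(dppf), bis(pinacolato)diboron, KOAc, 1,4-dioxane, 85 °C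
Reagents that add atoms: bis(pinacolato)diboron, CC1(C)OB(OC1(C)C)B1OC(C)(C)C(C)(C)O1
Why: Miyaura borylation of the aryl bromide, where the weak acetate base suppresses biaryl coupling of the product and the formyl group is tolerated.

Step 8
Reactants: 9 methyl 2-{3-[(Z)-2-bromo-2-(3,4-dimethoxyphenyl)ethenyl]-5-methoxy-2-(trifluoromethanesulfonyloxy)phenyl}acetate; 11 4,5-dimethoxy-2-(4,4,5,5-tetramethyl-1,3,2-dioxaborolan-2-yl)benzaldehyde
Product: 12 methyl 2-{3-[(Z)-2-(3,4-dimethoxyphenyl)-2-(2-formyl-4,5-dimethoxyphenyl)ethenyl]-5-methoxy-2-(trifluoromethanesulfonyloxy)phenyl}acetate (ring B cis to ring D)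
Conditions: Pd(PPh3)4, K3PO4, 1,4-dioxane/H2O, 85 °C
Reagents that add atoms: none
Why: Suzuki–Miyaura coupling with retention of alkene geometry, which places ring B cis to ring D as ring closure requires, the vinyl bromide reacting before the doubly ortho-substituted, electron-rich aryl triflate.

Step 9
Reactants: 12 methyl 2-{3-[(Z)-2-(3,4-dimethoxyphenyl)-2-(2-formyl-4,5-dimethoxyphenyl)ethenyl]-5-methoxy-2-(trifluoromethanesulfonyloxy)phenyl}acetate
Product: 13 methyl 2-{3-[(Z)-2-(3,4-dimethoxyphenyl)-2-(2-formyl-4,5-dimethoxyphenyl)ethenyl]-5-methoxy-2-(4,4,5,5-tetramethyl-1,3,2-dioxaborolan-2-yl)phenyl}acetate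
Conditions: Pd2(dba)3, XPhos, bis(pinacolato)diboron, KOAc, 1,4-dioxane, 80 °C
Reagents that add atoms: bis(pinacolato)diboron, CC1(C)OB(OC1(C)C)B1OC(C)(C)C(C)(C)O1
Why: Miyaura borylation of a hindered aryl triflate with a bulky biaryl phosphine, carried out before the enal is installed so that the arylpalladium intermediate has no acceptor for a Heck cyclisation, and at a temperature below that needed for C–H arylation onto ring B.

Step 10
Reactants: 13 methyl 2-{3-[(Z)-2-(3,4-dimethoxyphenyl)-2-(2-formyl-4,5-dimethoxyphenyl)ethenyl]-5-methoxy-2-(4,4,5,5-tetramethyl-1,3,2-dioxaborolan-2-yl)phenyl}acetate; 14 (triphenylphosphoranylidene)acetaldehyde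
Product: 15 methyl 2-{3-[(Z)-2-(3,4-dimethoxyphenyl)-2-{4,5-dimethoxy-2-[(E)-3-oxoprop-1-en-1-yl]phenyl}ethenyl]-5-methoxy-2-(4,4,5,5-tetramethyl-1,3,2-dioxaborolan-2-yl)phenyl}acetate
Conditions: toluene, 80 °C
Reagents that add atoms: none
Why: Wittig olefination with a stabilised, non-basic ylide, which should give the E-enal and leave the boronate, the ester and the triarylethene untouched.

Step 11
Reactants: 15 methyl 2-{3-[(Z)-2-(3,4-dimethoxyphenyl)-2-{4,5-dimethoxy-2-[(E)-3-oxoprop-1-en-1-yl]phenyl}ethenyl]-5-methoxy-2-(4,4,5,5-tetramethyl-1,3,2-dioxaborolan-2-yl)phenyl}acetate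
Product: 16 methyl 2-[(5S)-10-(3,4-dimethoxyphenyl)-2,7,8-trimethoxy-5-(2-oxoethyl)-5H-dibenzo[a,d][7]annulen-4-yl]acetate (C8 S, C9=C10 double bond in the ring)
Conditions: [RhCl(C2H4)2]2, 2,5-diphenylbicyclo[2.2.2]octa-2,5-diene (whichever enantiomer gives S at C8), K3PO4, 1,4-dioxane/H2O, 50 °C
Reagents that add atoms: none
Why: Intramolecular rhodium-catalysed asymmetric 1,4-addition (Hayashi–Miyaura reaction), in which the D6 aryl-rhodium species is held next to the enal by the Z-alkene, inserts 7-exo-trig and is protonated to the aldehyde; C8 is the only stereocentre formed on an achiral substrate, so the chiral diene ligand alone fixes it as S.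

Step 12
Reactants: 16 methyl 2-[(5S)-10-(3,4-dimethoxyphenyl)-2,7,8-trimethoxy-5-(2-oxoethyl)-5H-dibenzo[a,d][7]annulen-4-yl]acetate
Product: 17 methyl 2-[(5S,10R)-10-(3,4-dimethoxyphenyl)-2,7,8-trimethoxy-5-(2-oxoethyl)-10,11-dihydro-5H-dibenzo[a,d][7]annulen-4-yl]acetate (C8 S, C9 R; H8 and H9 cis)
Conditions: H2 (5 bar), Pd/C, EtOAc, rt
Reagents that add atoms: none
Why: Heterogeneous catalytic hydrogenation with syn delivery of hydrogen; the C8 side chain, pushed pseudoaxial by peri strain with the D5 arm, hangs over one face of the C9=C10 bond, so the catalyst should bind the opposite face and place H9 cis to H8, which sets C9 as R with ring E and the C8 chain on the same side.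

Step 13
Reactants: 17 methyl 2-[(5S,10R)-10-(3,4-dimethoxyphenyl)-2,7,8-trimethoxy-5-(2-oxoethyl)-10,11-dihydro-5H-dibenzo[a,d][7]annulen-4-yl]acetate; 18 1-(triphenylphosphoranylidene)propan-2-one
Product: 19 methyl 2-{(5S,10R)-10-(3,4-dimethoxyphenyl)-2,7,8-trimethoxy-5-[(2E)-4-oxopent-2-en-1-yl]-10,11-dihydro-5H-dibenzo[a,d][7]annulen-4-yl}acetate
Conditions: CH2Cl2, 40 °C
Reagents that add atoms: none
Why: Wittig olefination with the stabilised acetonyl ylide, which should give the E-enone under neutral conditions that do not start any enolate chemistry of the arylacetate.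

Step 14
Reactants: 19 methyl 2-{(5S,10R)-10-(3,4-dimethoxyphenyl)-2,7,8-trimethoxy-5-[(2E)-4-oxopent-2-en-1-yl]-10,11-dihydro-5H-dibenzo[a,d][7]annulen-4-yl}acetate
Product: 21 ring-A cyclohexane-1,3-dione (C8 S and C9 R; mixture at the two new ring-A sp3 carbons), via Michael adduct keto ester 20 (not isolated)
Conditions: NaOMe (3 equiv), MeOH, 65 °C; then aq. HCl
Reagents that add atoms: none
Why: Methoxide generates the ring-D arylacetate enolate, which adds to the β-carbon of the E-enone tethered through C7 and C8 and so closes ring C (6-exo-trig) through an sp3–sp3 bond between the two future ring-A carbons that will carry ring D and C7. Proton transfer then gives the methyl ketone enolate, which acylates on the ester (6-exo-trig Claisen closure of the Dieckmann type) and closes ring A between the future CH lying between the two oxygens and the oxygenated carbon next to the biaryl carbon. The closest known reaction type is the Michael–Claisen condensation of enones with ester enolates to cyclohexane-1,3-diones, here with an arylacetate donor and an intramolecular first step. The two sp3 stereocentres formed in ring A are left uncontrolled because both are erased in step 15, and C8 and C9 are far too weakly acidic to epimerise in methoxide. Only constitutional selectivity is needed: the alternative closures (aldol of the arylacetate enolate onto the ketone, eight-membered; acylation by the ketone enolate before the Michael step, ten-membered) are disfavoured, and all reversible steps drain into the stabilised dione enolate.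

Step 15
Reactants: 21 ring-A cyclohexane-1,3-dione
Product: 23 ring-A dimethyl ether (heptamethyl ether of the target; C8 S and C9 R), via vinylogous methyl ester 22 (not isolated)
Conditions: I2 (2.2 equiv), MeOH, 65 °C
Reagents that add atoms: methanol, CO
Why: Iodine-mediated dehydrogenative aromatisation in methanol, in which the acid formed in situ makes the methyl enol ethers and α-iodination followed by loss of HI gives the arene; this removes the two uncontrolled ring-A centres and is too mild to dehydrogenate the C7–C8 bond.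

Step 16
Reactants: 23 ring-A dimethyl ether (heptamethyl ether of the target)
Product: 24 target heptaphenol CNP0306974.2 (C8 S, C9 R)
Conditions: BBr3 (excess), CH2Cl2, −78 °C to rt; then MeOH, H2O
Reagents that add atoms: none
Why: Lewis acid cleavage of aryl methyl ethers, in which bromide attacks each boron-activated methyl group; C8 and C9 carry no leaving group and should keep their configuration.

**Compound list**

1 | 2-hydroxy-5-methoxybenzaldehyde | COc1ccc(O)c(C=O)c1 | starting material
2 | allyl bromide (3-bromoprop-1-ene) | C=CCBr | starting material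
3 | 5-methoxy-2-(prop-2-en-1-yloxy)benzaldehyde | COc1ccc(OCC=C)c(C=O)c1 | intermediate
4 | 2-hydroxy-5-methoxy-3-(prop-2-en-1-yl)benzaldehyde | COc1cc(CC=C)c(O)c(C=O)c1 | intermediate
5 | 2-formyl-4-methoxy-6-(prop-2-en-1-yl)phenyl trifluoromethanesulfonate | COc1cc(CC=C)c(OS(=O)(=O)C(F)(F)F)c(C=O)c1 | intermediate
6 | 2-(2,2-dibromoethenyl)-4-methoxy-6-(prop-2-en-1-yl)phenyl trifluoromethanesulfonate | COc1cc(CC=C)c(OS(=O)(=O)C(F)(F)F)c(C=C(Br)Br)c1 | intermediate
7 | methyl 2-[3-(2,2-dibromoethenyl)-5-methoxy-2-(trifluoromethanesulfonyloxy)phenyl]acetate | COc1cc(CC(=O)OC)c(OS(=O)(=O)C(F)(F)F)c(C=C(Br)Br)c1 | intermediate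
8 | (3,4-dimethoxyphenyl)boronic acid | COc1ccc(B(O)O)cc1OC | starting material
9 | methyl 2-{3-[(Z)-2-bromo-2-(3,4-dimethoxyphenyl)ethenyl]-5-methoxy-2-(trifluoromethanesulfonyloxy)phenyl}acetate (ring E trans to ring D) | COc1cc(CC(=O)OC)c(OS(=O)(=O)C(F)(F)F)c(/C=C(/c2ccc(OC)c(OC)c2)Br)c1 | intermediate
10 | 2-bromo-4,5-dimethoxybenzaldehyde | COc1cc(Br)c(C=O)cc1OC | starting material
11 | 4,5-dimethoxy-2-(4,4,5,5-tetramethyl-1,3,2-dioxaborolan-2-yl)benzaldehyde | COc1cc(B2OC(C)(C)C(C)(C)O2)c(C=O)cc1OC | intermediate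
12 | methyl 2-{3-[(Z)-2-(3,4-dimethoxyphenyl)-2-(2-formyl-4,5-dimethoxyphenyl)ethenyl]-5-methoxy-2-(trifluoromethanesulfonyloxy)phenyl}acetate (ring B cis to ring D) | COc1cc(CC(=O)OC)c(OS(=O)(=O)C(F)(F)F)c(/C=C(/c2ccc(OC)c(OC)c2)c2cc(OC)c(OC)cc2C=O)c1 | intermediate
13 | methyl 2-{3-[(Z)-2-(3,4-dimethoxyphenyl)-2-(2-formyl-4,5-dimethoxyphenyl)ethenyl]-5-methoxy-2-(4,4,5,5-tetramethyl-1,3,2-dioxaborolan-2-yl)phenyl}acetate | COc1cc(CC(=O)OC)c(B2OC(C)(C)C(C)(C)O2)c(/C=C(/c3ccc(OC)c(OC)c3)c3cc(OC)c(OC)cc3C=O)c1 | intermediate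
14 | (triphenylphosphoranylidene)acetaldehyde | O=CC=P(c1ccccc1)(c1ccccc1)c1ccccc1 | starting material
15 | methyl 2-{3-[(Z)-2-(3,4-dimethoxyphenyl)-2-{4,5-dimethoxy-2-[(E)-3-oxoprop-1-en-1-yl]phenyl}ethenyl]-5-methoxy-2-(4,4,5,5-tetramethyl-1,3,2-dioxaborolan-2-yl)phenyl}acetate | COc1cc(CC(=O)OC)c(B2OC(C)(C)C(C)(C)O2)c(/C=C(/c3ccc(OC)c(OC)c3)c3cc(OC)c(OC)cc3/C=C/C=O)c1 | intermediate
16 | methyl 2-[(5S)-10-(3,4-dimethoxyphenyl)-2,7,8-trimethoxy-5-(2-oxoethyl)-5H-dibenzo[a,d][7]annulen-4-yl]acetate (C8 S) | O=CC[C@H]1c2cc(OC)c(OC)cc2C(c2ccc(OC)c(OC)c2)=Cc2cc(OC)cc(CC(=O)OC)c21 | intermediate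
17 | methyl 2-[(5S,10R)-10-(3,4-dimethoxyphenyl)-2,7,8-trimethoxy-5-(2-oxoethyl)-10,11-dihydro-5H-dibenzo[a,d][7]annulen-4-yl]acetate (C8 S, C9 R) | O=CC[C@H]1c2cc(OC)c(OC)cc2[C@@H](c2ccc(OC)c(OC)c2)Cc2cc(OC)cc(CC(=O)OC)c21 | intermediate
18 | 1-(triphenylphosphoranylidene)propan-2-one | CC(=O)C=P(c1ccccc1)(c1ccccc1)c1ccccc1 | starting material
19 | methyl 2-{(5S,10R)-10-(3,4-dimethoxyphenyl)-2,7,8-trimethoxy-5-[(2E)-4-oxopent-2-en-1-yl]-10,11-dihydro-5H-dibenzo[a,d][7]annulen-4-yl}acetate (key-step precursor) | CC(=O)/C=C/C[C@H]1c2cc(OC)c(OC)cc2[C@@H](c2ccc(OC)c(OC)c2)Cc2cc(OC)cc(CC(=O)OC)c21 | intermediate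
20 | Michael adduct keto ester: ring C closed, methyl ester on the ring-C carbon bonded to D5, 2-oxopropyl on the neighbouring ring-C carbon (C8 S, C9 R; mixture at the two new centres) | CC(=O)CC1C[C@H]2c3cc(OC)c(OC)cc3[C@@H](c3ccc(OC)c(OC)c3)Cc3cc(OC)cc(C1C(=O)OC)c32 | intermediate (not isolated)
21 | ring-A cyclohexane-1,3-dione: pentacycle with rings C and A closed, five aryl methyl ethers (C8 S, C9 R; mixture at the two ring-A sp3 CH carbons) | O=C1CC(=O)C2C(C1)C[C@H]1c3cc(OC)c(OC)cc3[C@@H](c3ccc(OC)c(OC)c3)Cc3cc(OC)cc2c31 | intermediate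
22 | vinylogous methyl ester of 21, with the enol ether at the ring-A carbonyl remote from ring D (C8 S, C9 R) | COC1=CC(=O)C2C(C1)C[C@H]1c3cc(OC)c(OC)cc3[C@@H](c3ccc(OC)c(OC)c3)Cc3cc(OC)cc2c31 | intermediate (not isolated)
23 | heptamethyl ether of the target, ring A as 1,3-dimethoxyarene (C8 S, C9 R) | COc1cc(OC)c2c(c1)C[C@H]1c3cc(OC)c(OC)cc3[C@@H](c3ccc(OC)c(OC)c3)Cc3cc(OC)cc-2c31 | intermediate
24 | CNP0306974.2, heptaphenol (C8 S, C9 R; H8 and H9 cis) | Oc1cc(O)c2c(c1)C[C@H]1c3cc(O)c(O)cc3[C@@H](c3ccc(O)c(O)c3)Cc3cc(O)cc-2c31 | target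

**Step count**

Total steps: 16. Longest linear sequence: 15 (steps 1–6 and 8–16, from compound 1); step 7 is a one-step side branch.

**Three steps most likely to fail**

1. Step 11 (rhodium-catalysed ring closure). Transmetalation of the doubly ortho-substituted boronate may be slower than protodeboronation, or the ring-forming transition state may erode the enantioface selection. The fallback sets out from 12. Wittig olefination with 14 (toluene, 80 °C) gives the triflate enal F1. Pd(OAc)2, PPh3 and Et3N in MeCN at 80 °C then close the seven-membered ring by a 7-exo-trig Heck reaction and give the exocyclic enal F2 (C8=CH–CHO, formyl group on the ring-B side as expected from syn insertion and syn elimination). Enantioselective iminium transfer hydrogenation (Hantzsch ester, a chiral 5-benzyl-2-tert-butyl-3-methylimidazolidin-4-one trifluoroacetate, CHCl3, 0 °C) delivers hydride to C8 and comes back to the route at 16.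

2. Step 12 (hydrogenation that sets C9). Facial selectivity may be poor, or the reduction of the hindered triaryl alkene may stall. The fallback sets out from 12 and fixes C9 by catalyst control before the ring is closed. Iridium-catalysed asymmetric hydrogenation of the open-chain triarylethene ([Ir(cod)(L)][B(C6H3(CF3)2)4] with L a chiral phosphinooxazoline, H2 50 bar, CH2Cl2) gives the (R)-diarylalkane triflate F3. Miyaura borylation under the conditions of step 9 gives the boronate F4, and Wittig olefination with 14 gives the enal F5. The rhodium-catalysed cyclisation of step 11, with the diene enantiomer that gives S at C8, then forms the saturated ring and comes back to the route at 17.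

3. Step 14 (Michael–Claisen cascade). Deconjugation of the enone and intermolecular condensation, or a reversible Michael addition that is not followed by acylation, may outrun the cascade. The fallback sets out from 17 and adds an activating ester to the acceptor. Knoevenagel condensation with methyl acetoacetate (piperidine, AcOH, CH2Cl2) gives the alkylidene acetoacetate F6. NaOMe in MeOH then drives the same intramolecular Michael addition of the arylacetate, followed by Claisen closure through the acetyl methyl group, to the ring-A dione methyl ester F7. Saponification and decarboxylation (aq. NaOH, then HCl, 60 °C) come back to the route at 21.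

**Further compounds**

F1 | step 11 | methyl 2-{3-[(Z)-2-(3,4-dimethoxyphenyl)-2-{4,5-dimethoxy-2-[(E)-3-oxoprop-1-en-1-yl]phenyl}ethenyl]-5-methoxy-2-(trifluoromethanesulfonyloxy)phenyl}acetate | COc1cc(CC(=O)OC)c(OS(=O)(=O)C(F)(F)F)c(/C=C(/c2ccc(OC)c(OC)c2)c2cc(OC)c(OC)cc2/C=C/C=O)c1
F2 | step 11 | methyl 2-[10-(3,4-dimethoxyphenyl)-2,7,8-trimethoxy-5-(2-oxoethylidene)-5H-dibenzo[a,d][7]annulen-4-yl]acetate (formyl group cis to ring B) | O=C/C=C1\c2cc(OC)c(OC)cc2C(c2ccc(OC)c(OC)c2)=Cc2cc(OC)cc(CC(=O)OC)c21
F3 | step 12 | methyl 2-{3-[(2R)-2-(3,4-dimethoxyphenyl)-2-(2-formyl-4,5-dimethoxyphenyl)ethyl]-5-methoxy-2-(trifluoromethanesulfonyloxy)phenyl}acetate | COc1cc(CC(=O)OC)c(OS(=O)(=O)C(F)(F)F)c(C[C@H](c2ccc(OC)c(OC)c2)c2cc(OC)c(OC)cc2C=O)c1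
F4 | step 12 | methyl 2-{3-[(2R)-2-(3,4-dimethoxyphenyl)-2-(2-formyl-4,5-dimethoxyphenyl)ethyl]-5-methoxy-2-(4,4,5,5-tetramethyl-1,3,2-dioxaborolan-2-yl)phenyl}acetate | COc1cc(CC(=O)OC)c(B2OC(C)(C)C(C)(C)O2)c(C[C@H](c3ccc(OC)c(OC)c3)c3cc(OC)c(OC)cc3C=O)c1
F5 | step 12 | methyl 2-{3-[(2R)-2-(3,4-dimethoxyphenyl)-2-{4,5-dimethoxy-2-[(E)-3-oxoprop-1-en-1-yl]phenyl}ethyl]-5-methoxy-2-(4,4,5,5-tetramethyl-1,3,2-dioxaborolan-2-yl)phenyl}acetate | COc1cc(CC(=O)OC)c(B2OC(C)(C)C(C)(C)O2)c(C[C@H](c3ccc(OC)c(OC)c3)c3cc(OC)c(OC)cc3/C=C/C=O)c1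
F6 | step 14 | alkylidene acetoacetate of 17: methyl 2-acetyl-4-[(5S,10R)-dibenzosuberan-5-yl]but-2-enoate bearing the substituents of 17 (E/Z mixture; C8 S, C9 R) | CC(=O)C(C(=O)OC)=CC[C@H]1c2cc(OC)c(OC)cc2[C@@H](c2ccc(OC)c(OC)c2)Cc2cc(OC)cc(CC(=O)OC)c21
F7 | step 14 | ring-A dione methyl ester: compound 21 with a methoxycarbonyl group on the ring-A CH2 next to the C7-bearing carbon (C8 S, C9 R; mixture at the ring-A sp3 carbons) | COC(=O)C1C(=O)CC(=O)C2C1C[C@H]1c3cc(OC)c(OC)cc3[C@@H](c3ccc(OC)c(OC)c3)Cc3cc(OC)cc2c31
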